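## Structural features

The target 19 is a dihydroflavonol: benzene ring A is fused through C4a–C8a to the six-membered pyranone ring C (O1, C2, C3, C4), and phenyl ring B sits on C2. Ring A is hexasubstituted, with O1 on C8a, methoxy on C8, hydroxyl on C7, a prenyl chain on C6, hydroxyl on C5 and the ketone carbon C4 on C4a. The two stereocentres are adjacent: C2 (benzylic, bonded to O1 and phenyl) and C3 (a carbinol next to the C4 ketone) are trans and both R. The prenyl double bond lies between two free phenols and closes to a dimethylchroman under strong acid. The beta-aryloxy ketone opens at O1–C2 under base, and the alpha-hydroxy ketone can epimerise or oxidise to the flavonol. The real difficulty is to place four different oxygens and the prenyl group on ring A in a fixed order while delivering trans-C2/C3 as one enantiomer under mild conditions. The feature exploited is that C5–OH is para to C8–OMe, so ring A is a para-methoxyphenol, and C8a lies between C8 and the acyl-bearing C4a. In the derived quinone monoketal C8a becomes an electrophilic CH, so O1–C8a can be made last, from a C–H bond.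

## Logic of the disconnections

19 ⇒ 18. The O3–Si bond and the O7–CH2 acetal bond are cut. Nothing skeletal changes; the gain is that O3 and O7 stay masked through the oxidation. The demand is one final acid step mild enough to spare the prenyl alkene between two phenols.

18 ⇒ 16 (through 17). The O1–C8a bond is cut, which opens ring C and turns C8a into a C–H. This removes the fourth ring-A oxygen from the synthetic problem and leaves an open-chain ketone whose two stereocentres can be bought. The forward step must oxidise only the para-methoxyphenol, must close through the oxygen on C2 and not the one on C3, and must not touch C2 or C3.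

16 ⇒ 8 + 13 (through 14 and 15). The C4–C4a aryl–carbonyl bond is cut, and the C5 phenol and the C2 hydroxyl are re-masked. This splits the molecule into an achiral arene and a chiral three-carbon unit of similar size. The forward step needs metalation at the one ring position next to the C5 oxygen, and masks on O5 and on the C2 oxygen that fall together under acid too weak to remove the O7 acetal or the O3 silyl ether.

8 ⇒ 5 + 6 (through 7). The C6–CH2 bond of the prenyl group is cut. The site lies between the two acetal oxygens of 5, so the forward metalation is unambiguous; the allylation must occur at the primary carbon of 6.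

5 ⇒ 4 ⇒ 2 ⇒ 1 (through 3). The acetal bonds on O5 and O7 are cut, and the C5–O bond is traced back to the formyl carbon of 1. All three ring oxygens then come from 1, and because the two phenolic oxygens appear in different steps they can carry different masks at no extra cost. The demand is aryl migration, not hydride migration, in the oxidation of 2.

13 ⇒ 12 ⇒ 11 ⇒ 10 ⇒ 9. The enol ether is traced to an allyl ether, the amide to the methyl ester, the O–Si bond on the alpha oxygen is cut, and the benzylic C–O bond is cut back to the epoxide of 9. Both stereocentres then come from one commercial compound, and the two oxygens are differentiated from the moment the epoxide opens. The forward opening must occur at the benzylic carbon with clean inversion.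

## Other disconnections considered

Alternative 1: The cut takes out C4 as carbon monoxide A4 and breaks C4a–C4, C4–C3 and O1–C2 at the flavone oxidation level, leading to ortho-iodophenol A2 and phenylacetylene A3. In the forward step PdCl2(PPh3)2 is reduced to zerovalent palladium, inserts into the C4a–I bond of A2, takes up A4 and couples with A3 to give ynone A5. Amine-assisted 6-endo addition of the phenol oxygen should then give flavone A1.
- In favour: the reaction class is well established, three bonds and ring C form in one operation, and A3 and A4 are trivial. On mechanistic certainty and on bonds formed per step this alternative is better than the chosen plan.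
- Against: A1 is flat. Both C2 and C3 would have to be created afterwards by enantioselective reduction of the C2=C3 bond beside a prenyl alkene and trans-selective hydroxylation at C3, which is where the target is hardest. A2 is a hexasubstituted benzene with four oxygens already differentiated, and its C–I bond is flanked on both sides. Closure of A5 in the 5-exo sense is a possible competitor.
- Comparison: the chosen route carries both stereocentres from 9 and needs only the three oxygens of 1, so it should be shorter after the key step and start from a simpler arene. Its key step is less certain.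

Alternative 2: The cut is the C2–C3 bond, leading to the tertiary alpha-hydroxy aldehyde A7 on a dihydrobenzofuran. In the forward step an acid- or base-promoted alpha-ketol shift moves C2 from the carbinol carbon to the formyl carbon. The carbinol carbon becomes the C4 ketone and the five-membered ring expands to ring C of A6.
- In favour: the aldehyde-to-aryl-ketone change and the ring expansion give a thermodynamic drive, the migrating carbon keeps its configuration, and A6 has O3 free at the correct oxidation level. It builds a skeletal C–C bond and a stereocentre in the key step, which the chosen plan does not; on those two points it is better.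
- Against: migration of the aryl carbon C4a instead of C2 would expand the ring the wrong way. The new C3 centre relies on the thermodynamic trans preference. A7 would come from ketone A8, whose C2 hydrogen lies between a carbonyl, an ether oxygen and a phenyl group and should racemise easily. Ring A again needs all four oxygens in place.
- Comparison: both plans rest on an untested ring-forming step, so they are equal on that point. The chosen plan has the more accessible precursor and configurationally secure intermediates, and should need fewer steps.

Alternative 3: The cut is C4–C4a together with O1–C2, leading to phenol A10 and epoxy aldehyde A11. In the forward step A10, deprotonated with EtMgBr, adds through C4a to the aldehyde of A11. The phenol oxygen then opens the epoxide at the benzylic carbon with inversion to give flavan-3,4-diol A9.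
- In favour: the route is convergent and makes two bonds and ring C in one operation. Both stereocentres come from an oxirane of the same configuration as in 9, so the chirality source is equal to that of the chosen plan. A10 has a single free ortho position, so the C–C bond formation is regiochemically unambiguous, which is better than the directed lithiation of the chosen route.
- Against: A10 needs four differentiated oxygens before the key step. The Lewis-acidic medium may ionise the benzylic C–O bond and erode C2. Attack of the phenol oxygen on the nearer epoxide carbon would close a five-membered ring. A9 is at the wrong oxidation level, so its C4 carbinol must be oxidised selectively beside the C3 carbinol. A11 is a sensitive alpha-epoxy aldehyde.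
- Comparison: the key step is better on bonds formed and equal on chirality source. The chosen plan avoids the redox correction and the tetraoxygenated phenol and should be shorter overall.

Key step: step 10

Remark on the chemistry: the descriptors were checked against the structures. 9 is (2R,3S); inversion at its benzylic carbon in step 5 gives the (2R,3R) arrangement, which is carried unchanged into 16, 18 and 19. Compounds 5, 7, 8, 14 and 15 carry a 1-ethoxyethyl acetal and are mixtures of both configurations at the acetal carbon; that centre is removed in step 9 and is left open in the SMILES.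

## Steps

Step 1
Reactants: 1 isovanillin (3-hydroxy-4-methoxybenzaldehyde)
Product: 2 4-methoxy-3-(methoxymethoxy)benzaldehyde
Conditions: MOMCl, i-Pr2NEt, CH2Cl2, 0 °C → rt
Reagents that add atoms: chloromethyl methyl ether, COCCl
Why: Williamson-type O-alkylation of the phenol; this oxygen becomes O7, and its acetal survives to the last step and serves as one of the two directing groups for the first lithiation.

Step 2
Reactants: 2 4-methoxy-3-(methoxymethoxy)benzaldehyde
Product: 4 4-methoxy-3-(methoxymethoxy)phenol, via aryl formate 3 (not isolated)
Conditions: mCPBA, NaHCO3, CH2Cl2, 0 °C → rt; then K2CO3 (cat.), MeOH, rt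
Reagents that add atoms: 3-chloroperoxybenzoic acid, O=C(OO)c1cccc(Cl)c1
Why: Baeyer–Villiger (Dakin-type) oxidation; the electron-rich aryl group para to methoxy migrates in the Criegee intermediate, and methanolysis of the formate frees the phenol that becomes O5.

Step 3
Reactants: 4 4-methoxy-3-(methoxymethoxy)phenol
Product: 5 1-(1-ethoxyethoxy)-4-methoxy-3-(methoxymethoxy)benzene
Conditions: ethyl vinyl ether, PPTS (cat.), CH2Cl2, 0 °C → rt
Reagents that add atoms: ethyl vinyl ether, C=COCC
Why: acid-catalysed addition of the phenol to an enol ether (mixed acetal formation); the ethoxyethyl acetal directs lithiation like a MOM group but is cleaved by acid too weak to touch the MOM or silyl ethers.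

Step 4
Reactants: 5 1-(1-ethoxyethoxy)-4-methoxy-3-(methoxymethoxy)benzene; 6 prenyl bromide (1-bromo-3-methylbut-2-ene)
Product: 8 1-(1-ethoxyethoxy)-4-methoxy-3-(methoxymethoxy)-2-(3-methylbut-2-enyl)benzene, via aryllithium 7 (not isolated)
Conditions: n-BuLi, THF, 0 °C; then CuBr·SMe2 (10 mol %), 6, −78 °C → rt
Reagents that add atoms: none
Why: directed ortho-metalation at the only carbon flanked by both acetal oxygens, then copper-catalysed SN2 allylation at the primary carbon of 6, which puts the prenyl group on the future C6.

Step 5
Reactants: 9 methyl (2R,3S)-3-phenyloxirane-2-carboxylate (methyl (2R,3S)-3-phenylglycidate)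
Product: 10 methyl (2R,3R)-2-hydroxy-3-phenyl-3-(prop-2-enyloxy)propanoate
Conditions: allyl alcohol (5 equiv), BF3·OEt2 (10 mol %), CH2Cl2, −20 → 0 °C
Reagents that add atoms: allyl alcohol, C=CCO
Why: Lewis acid-catalysed alcoholysis of an aryl epoxide at the benzylic carbon; the ester disfavours attack at C2 and full ionisation, so backside attack should set C3 as R while C2 is untouched, giving the anti arrangement with the two oxygens already differentiated.

Step 6
Reactants: 10 methyl (2R,3R)-2-hydroxy-3-phenyl-3-(prop-2-enyloxy)propanoate
Product: 11 methyl (2R,3R)-2-(tert-butyldimethylsilyloxy)-3-phenyl-3-(prop-2-enyloxy)propanoate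
Conditions: TBSOTf, 2,6-lutidine, CH2Cl2, 0 °C
Reagents that add atoms: tert-butyldimethylsilyl trifluoromethanesulfonate, CC(C)(C)[Si](C)(C)OS(=O)(=O)C(F)(F)F
Why: silylation of the only free hydroxyl; the silyl ether blocks the oxygen that becomes O3 so that it cannot take part in the later ring closure.

Step 7
Reactants: 11 methyl (2R,3R)-2-(tert-butyldimethylsilyloxy)-3-phenyl-3-(prop-2-enyloxy)propanoate
Product: 12 (2R,3R)-2-(tert-butyldimethylsilyloxy)-N-methoxy-N-methyl-3-phenyl-3-(prop-2-enyloxy)propanamide
Conditions: MeNH(OMe)·HCl, i-PrMgCl, THF, −20 → 0 °C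
Reagents that add atoms: N,O-dimethylhydroxylamine hydrochloride, CNOC.Cl
Why: aminolysis of the ester by the chloromagnesium amide formed in the flask (N-methoxy-N-methylamide formation); the low temperature and the non-enolising nucleophile should keep C2 intact.

Step 8
Reactants: 12 (2R,3R)-2-(tert-butyldimethylsilyloxy)-N-methoxy-N-methyl-3-phenyl-3-(prop-2-enyloxy)propanamide
Product: 13 (2R,3R)-2-(tert-butyldimethylsilyloxy)-N-methoxy-N-methyl-3-phenyl-3-[(E)-prop-1-enyloxy]propanamide
Conditions: [Ir(cod)(PMePh2)2]PF6 (2 mol %, H2-activated), THF, rt
Reagents that add atoms: none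
Why: iridium hydride-catalysed isomerisation of an allyl ether to the (E)-prop-1-enyl ether; the enol ether tolerates organolithiums but falls to very mild acid, and the step is run before any prenyl group is present.

Step 9
Reactants: 8 1-(1-ethoxyethoxy)-4-methoxy-3-(methoxymethoxy)-2-(3-methylbut-2-enyl)benzene; 13 (2R,3R)-2-(tert-butyldimethylsilyloxy)-N-methoxy-N-methyl-3-phenyl-3-[(E)-prop-1-enyloxy]propanamide
Product: 16 (2R,3R)-2-(tert-butyldimethylsilyloxy)-3-hydroxy-1-[2-hydroxy-5-methoxy-4-(methoxymethoxy)-3-(3-methylbut-2-enyl)phenyl]-3-phenylpropan-1-one, via aryllithium 14 (not isolated), via protected ketone 15 (not isolated)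
Conditions: s-BuLi, TMEDA, THF, −78 °C; then 13, −78 → −40 °C; aq. NH4Cl; then PPTS (20 mol %), MeOH, rt → 35 °C
Reagents that add atoms: none
Why: directed ortho-lithiation next to the ethoxyethyl acetal (the only acetal with a free ortho position), then Weinreb ketone synthesis through the chelated tetrahedral adduct, which prevents over-addition. Acetal exchange with methanol then removes the aryl ethoxyethyl group and the enol ether together, while the aryl MOM ether and the secondary silyl ether should remain.

Step 10
Reactants: 16 (2R,3R)-2-(tert-butyldimethylsilyloxy)-3-hydroxy-1-[2-hydroxy-5-methoxy-4-(methoxymethoxy)-3-(3-methylbut-2-enyl)phenyl]-3-phenylpropan-1-one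
Product: 18 (2R,3R)-3-(tert-butyldimethylsilyloxy)-5-hydroxy-8-methoxy-7-(methoxymethoxy)-6-(3-methylbut-2-enyl)-2-phenyl-2,3-dihydro-4H-chromen-4-one, via quinone monoketal 17 (not isolated)
Conditions: graphite anode, Pt cathode, undivided cell, constant current (2.2 F/mol), LiClO4, 2,6-lutidine, MeOH, 0 °C; then MeOH removed cold, CH2Cl2, AcOH (cat.), 0 °C → rt
Reagents that add atoms: methanol, CO (supplies the second methoxy group of ketal 17; one of the two ketal methoxy groups stays on C8 of 18)
Why: Proposed new method: two-electron anodic oxidation of the para-methoxyphenol, eased by 2,6-lutidine, gives a phenoxonium ion that methanol traps at C8, the para carbon already bearing a methoxy group, to form quinone monoketal 17; this part is the established anodic synthesis of quinone monoketals. In 17 the C4a=C8a double bond is activated by both the ring carbonyl at C5 and the side-chain ketone at C4, and C8a is its only hydrogen-bearing beta carbon, so the hydroxyl on C2 should add there in a 6-endo-trig oxa-Michael closure that forms O1–C8a and ring C. Acid-assisted loss of one ketal methoxy group from C8 and of the proton on C8a then restores the arene with C8–OMe and C5–OH; the closest known reaction type is the addition–elimination of carbon, nitrogen and sulfur nucleophiles on quinone monoketals, which has not been shown as an intramolecular alkoxy closure to a chromanone. No stereocentre is created: C2 and C3 come from 9, no bond to either is made or broken, and the 2,3-trans product is also the more stable arrangement. The step needs oxidation of the phenol and not of the prenyl alkene (the phenol oxidises at a much lower potential, and the charge is limited), closure through the C2 oxygen and not the C3 oxygen (the silyl ether on O3 blocks the five-membered closure), and addition of the internal hydroxyl and not of methanol (methanol is removed before the closure is triggered). Passing the charge at 0 °C before closure begins also keeps 18, itself an even more electron-rich para-methoxyphenol, out of the electrolysis.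

Step 11
Reactants: 18 (2R,3R)-3-(tert-butyldimethylsilyloxy)-5-hydroxy-8-methoxy-7-(methoxymethoxy)-6-(3-methylbut-2-enyl)-2-phenyl-2,3-dihydro-4H-chromen-4-one
Product: 19 (2R,3R)-3,5,7-trihydroxy-8-methoxy-6-(3-methylbut-2-enyl)-2-phenyl-2,3-dihydro-4H-chromen-4-one (CNP0291135.2)
Conditions: HCl (ca. 1 M) in MeOH, rt → 35 °C
Reagents that add atoms: none
Why: acid-catalysed acetal exchange removes the aryl MOM group and solvolysis removes the secondary silyl ether in one operation; keeping the acid dilute and the temperature low should spare the prenyl alkene and leave C2 and C3 unchanged.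

## Compound list

1 | isovanillin (3-hydroxy-4-methoxybenzaldehyde) | COc1ccc(C=O)cc1O | starting material
2 | 4-methoxy-3-(methoxymethoxy)benzaldehyde | COCOc1cc(C=O)ccc1OC | intermediate
3 | 4-methoxy-3-(methoxymethoxy)phenyl formate | COCOc1cc(OC=O)ccc1OC | intermediate (not isolated)
4 | 4-methoxy-3-(methoxymethoxy)phenol | COCOc1cc(O)ccc1OC | intermediate
5 | 1-(1-ethoxyethoxy)-4-methoxy-3-(methoxymethoxy)benzene (both configurations at the acetal carbon) | CCOC(C)Oc1ccc(OC)c(OCOC)c1 | intermediate
6 | prenyl bromide (1-bromo-3-methylbut-2-ene) | CC(C)=CCBr | starting material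
7 | [6-(1-ethoxyethoxy)-3-methoxy-2-(methoxymethoxy)phenyl]lithium | CCOC(C)Oc1ccc(OC)c(OCOC)c1[Li] | intermediate (not isolated)
8 | 1-(1-ethoxyethoxy)-4-methoxy-3-(methoxymethoxy)-2-(3-methylbut-2-enyl)benzene (both configurations at the acetal carbon) | CCOC(C)Oc1ccc(OC)c(OCOC)c1CC=C(C)C | intermediate
9 | methyl (2R,3S)-3-phenyloxirane-2-carboxylate | COC(=O)[C@@H]1O[C@H]1c1ccccc1 | starting material
10 | methyl (2R,3R)-2-hydroxy-3-phenyl-3-(prop-2-enyloxy)propanoate | COC(=O)[C@H](O)[C@H](OCC=C)c1ccccc1 | intermediate
11 | methyl (2R,3R)-2-(tert-butyldimethylsilyloxy)-3-phenyl-3-(prop-2-enyloxy)propanoate | COC(=O)[C@H](O[Si](C)(C)C(C)(C)C)[C@H](OCC=C)c1ccccc1 | intermediate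
12 | (2R,3R)-2-(tert-butyldimethylsilyloxy)-N-methoxy-N-methyl-3-phenyl-3-(prop-2-enyloxy)propanamide | CON(C)C(=O)[C@H](O[Si](C)(C)C(C)(C)C)[C@H](OCC=C)c1ccccc1 | intermediate
13 | (2R,3R)-2-(tert-butyldimethylsilyloxy)-N-methoxy-N-methyl-3-phenyl-3-[(E)-prop-1-enyloxy]propanamide | CON(C)C(=O)[C@H](O[Si](C)(C)C(C)(C)C)[C@H](O/C=C/C)c1ccccc1 | intermediate
14 | [2-(1-ethoxyethoxy)-5-methoxy-4-(methoxymethoxy)-3-(3-methylbut-2-enyl)phenyl]lithium | CCOC(C)Oc1c([Li])cc(OC)c(OCOC)c1CC=C(C)C | intermediate (not isolated)
15 | (2R,3R)-2-(tert-butyldimethylsilyloxy)-1-[2-(1-ethoxyethoxy)-5-methoxy-4-(methoxymethoxy)-3-(3-methylbut-2-enyl)phenyl]-3-phenyl-3-[(E)-prop-1-enyloxy]propan-1-one (both configurations at the acetal carbon) | CCOC(C)Oc1c(C(=O)[C@H](O[Si](C)(C)C(C)(C)C)[C@H](O/C=C/C)c2ccccc2)cc(OC)c(OCOC)c1CC=C(C)C | intermediate (not isolated)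
16 | (2R,3R)-2-(tert-butyldimethylsilyloxy)-3-hydroxy-1-[2-hydroxy-5-methoxy-4-(methoxymethoxy)-3-(3-methylbut-2-enyl)phenyl]-3-phenylpropan-1-one | COc1cc(C(=O)[C@H](O[Si](C)(C)C(C)(C)C)[C@H](O)c2ccccc2)c(O)c(CC=C(C)C)c1OCOC | intermediate
17 | (2R,3R)-2-(tert-butyldimethylsilyloxy)-1-[3,3-dimethoxy-4-(methoxymethoxy)-5-(3-methylbut-2-enyl)-6-oxocyclohexa-1,4-dien-1-yl]-3-hydroxy-3-phenylpropan-1-one | COCOC1=C(CC=C(C)C)C(=O)C(C(=O)[C@H](O[Si](C)(C)C(C)(C)C)[C@H](O)c2ccccc2)=CC1(OC)OC | intermediate (not isolated)
18 | (2R,3R)-3-(tert-butyldimethylsilyloxy)-5-hydroxy-8-methoxy-7-(methoxymethoxy)-6-(3-methylbut-2-enyl)-2-phenyl-2,3-dihydro-4H-chromen-4-one | COc1c(OCOC)c(CC=C(C)C)c(O)c2c1O[C@H](c1ccccc1)[C@@H](O[Si](C)(C)C(C)(C)C)C2=O | intermediate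
19 | (2R,3R)-3,5,7-trihydroxy-8-methoxy-6-(3-methylbut-2-enyl)-2-phenyl-2,3-dihydro-4H-chromen-4-one | COc1c(O)c(CC=C(C)C)c(O)c2c1O[C@H](c1ccccc1)[C@@H](O)C2=O | target

## Step count and least certain steps

Total: 11 steps. Longest linear sequence: 7 steps (from 1 through steps 1–4 and 9–11; the branch from 9 through steps 5–11 is equally long).

Step 10 (proposed new method).
- What may go wrong: conjugate addition of methanol at C8a in place of the internal hydroxyl; further oxidation of the aromatised product if closure starts during electrolysis; loss of the benzylic proton of the prenyl group from the phenoxonium ion followed by chromene formation; silyl migration from O3 to the C2 oxygen followed by five-membered closure.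
- Fallback with known chemistry, setting out from 16 and returning at 18: PhI(OAc)2 in aqueous acetonitrile at 0 °C oxidatively demethylates the para-methoxyphenol to the acylquinone 2-[(2R,3R)-2-(tert-butyldimethylsilyloxy)-3-hydroxy-3-phenylpropanoyl]-5-(methoxymethoxy)-6-(3-methylbut-2-enyl)cyclohexa-2,5-diene-1,4-dione F1. The side-chain hydroxyl adds to the quinone carbon next to the acyl group (oxa-Michael addition to an acylquinone), and tautomerisation should give the hydroquinone (2R,3R)-3-(tert-butyldimethylsilyloxy)-5,8-dihydroxy-7-(methoxymethoxy)-6-(3-methylbut-2-enyl)-2-phenyl-2,3-dihydro-4H-chromen-4-one F2, kept reduced by a Na2S2O4 wash. Methylation with TMSCHN2 in methanol–toluene should take the free 8-OH and leave the 5-OH, which is hydrogen-bonded to the C4 carbonyl, so the sequence rejoins the route at 18.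

Step 9.
- What may go wrong: deprotonation at the benzylic-allylic CH2 of the prenyl group or ortho to the methoxy group in place of the position next to the ethoxyethyl acetal; enolisation of 13 by the aryllithium.
- Fallback, setting out from 8 and returning at 14: NBS (MeCN, NaHCO3, −20 °C) should brominate the ring carbon that is ortho to the ethoxyethyl oxygen and para to the MOM oxygen, giving 1-bromo-2-(1-ethoxyethoxy)-5-methoxy-4-(methoxymethoxy)-3-(3-methylbut-2-enyl)benzene F3. Bromine–lithium exchange (t-BuLi, THF, −78 °C) then generates the aryllithium at the site fixed by the halogen, which is 14.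

Step 11.
- What may go wrong: acid-catalysed addition of the C5 or C7 hydroxyl to the prenyl double bond (dimethylchroman formation) before the silyl ether has been cleaved.
- Fallback, setting out from 18 and returning at 19: HF·pyridine in THF–pyridine removes only the silyl ether and should give (2R,3R)-3,5-dihydroxy-8-methoxy-7-(methoxymethoxy)-6-(3-methylbut-2-enyl)-2-phenyl-2,3-dihydro-4H-chromen-4-one F4. ZnBr2 with n-PrSH in CH2Cl2 at 0 °C then transfers the methoxymethyl group to sulfur within minutes without a protic acid, giving 19.

Step 5.
- What may go wrong: partial ionisation at the benzylic carbon, so that the alcohol enters with retention and the anti relationship is eroded.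
- Fallback, setting out from 9 and returning at 10: KOH (1 equiv) in ethanol at 0 °C gives potassium (2R,3S)-3-phenyloxirane-2-carboxylate F5. NaOCH2CH=CH2 in allyl alcohol at 60 °C opens the carboxylate-deactivated epoxide by SN2 attack at the benzylic carbon without any Lewis acid, and acidification gives (2R,3R)-2-hydroxy-3-phenyl-3-(prop-2-enyloxy)propanoic acid F6. TMSCHN2 in methanol–toluene re-forms the methyl ester 10.

## Further compounds

F1 | step 10 | 2-[(2R,3R)-2-(tert-butyldimethylsilyloxy)-3-hydroxy-3-phenylpropanoyl]-5-(methoxymethoxy)-6-(3-methylbut-2-enyl)cyclohexa-2,5-diene-1,4-dione | COCOC1=C(CC=C(C)C)C(=O)C(C(=O)[C@H](O[Si](C)(C)C(C)(C)C)[C@H](O)c2ccccc2)=CC1=O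
F2 | step 10 | (2R,3R)-3-(tert-butyldimethylsilyloxy)-5,8-dihydroxy-7-(methoxymethoxy)-6-(3-methylbut-2-enyl)-2-phenyl-2,3-dihydro-4H-chromen-4-one | Oc1c(OCOC)c(CC=C(C)C)c(O)c2c1O[C@H](c1ccccc1)[C@@H](O[Si](C)(C)C(C)(C)C)C2=O
F3 | step 9 | 1-bromo-2-(1-ethoxyethoxy)-5-methoxy-4-(methoxymethoxy)-3-(3-methylbut-2-enyl)benzene (both configurations at the acetal carbon) | CCOC(C)Oc1c(Br)cc(OC)c(OCOC)c1CC=C(C)C
F4 | step 11 | (2R,3R)-3,5-dihydroxy-8-methoxy-7-(methoxymethoxy)-6-(3-methylbut-2-enyl)-2-phenyl-2,3-dihydro-4H-chromen-4-one | COc1c(OCOC)c(CC=C(C)C)c(O)c2c1O[C@H](c1ccccc1)[C@@H](O)C2=O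
F5 | step 5 | potassium (2R,3S)-3-phenyloxirane-2-carboxylate | [K+].[O-]C(=O)[C@@H]1O[C@H]1c1ccccc1
F6 | step 5 | (2R,3R)-2-hydroxy-3-phenyl-3-(prop-2-enyloxy)propanoic acid | OC(=O)[C@H](O)[C@H](OCC=C)c1ccccc1
A1 | alternative 1 | 8-methoxy-5,7-bis(methoxymethoxy)-6-(3-methylbut-2-enyl)flavone | COc1c(OCOC)c(CC=C(C)C)c(OCOC)c2c1OC(c1ccccc1)=CC2=O
A2 | alternative 1 | 2-iodo-6-methoxy-3,5-bis(methoxymethoxy)-4-(3-methylbut-2-enyl)phenol | COc1c(O)c(I)c(OCOC)c(CC=C(C)C)c1OCOC
A3 | alternative 1 | phenylacetylene | C#Cc1ccccc1
A4 | alternative 1 | carbon monoxide | [C-]#[O+]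
A5 | alternative 1 | 1-[2-hydroxy-3-methoxy-4,6-bis(methoxymethoxy)-5-(3-methylbut-2-enyl)phenyl]-3-phenylprop-2-yn-1-one | COc1c(O)c(C(=O)C#Cc2ccccc2)c(OCOC)c(CC=C(C)C)c1OCOC
A6 | alternative 2 | (2R,3R)-3-hydroxy-8-methoxy-7-(methoxymethoxy)-6-(3-methylbut-2-enyl)-5-(triisopropylsilyloxy)flavanone | COc1c(OCOC)c(CC=C(C)C)c(O[Si](C(C)C)(C(C)C)C(C)C)c2c1O[C@H](c1ccccc1)[C@@H](O)C2=O
A7 | alternative 2 | (2R)-3-hydroxy-7-methoxy-6-(methoxymethoxy)-5-(3-methylbut-2-enyl)-2-phenyl-4-(triisopropylsilyloxy)-2,3-dihydro-1-benzofuran-3-carbaldehyde (configuration at C3 left open) | COc1c(OCOC)c(CC=C(C)C)c(O[Si](C(C)C)(C(C)C)C(C)C)c2c1O[C@H](c1ccccc1)C2(O)C=O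
A8 | alternative 2 | (2R)-7-methoxy-6-(methoxymethoxy)-5-(3-methylbut-2-enyl)-2-phenyl-4-(triisopropylsilyloxy)-1-benzofuran-3(2H)-one | COc1c(OCOC)c(CC=C(C)C)c(O[Si](C(C)C)(C(C)C)C(C)C)c2c1O[C@H](c1ccccc1)C2=O
A9 | alternative 3 | (2R,3S,4R)-8-methoxy-5,7-bis(methoxymethoxy)-6-(3-methylbut-2-enyl)-2-phenyl-3,4-dihydro-2H-chromene-3,4-diol (2,3-trans; either C4 epimer serves) | COc1c(OCOC)c(CC=C(C)C)c(OCOC)c2c1O[C@H](c1ccccc1)[C@@H](O)[C@@H]2O
A10 | alternative 3 | 2-methoxy-3,5-bis(methoxymethoxy)-4-(3-methylbut-2-enyl)phenol | COc1c(O)cc(OCOC)c(CC=C(C)C)c1OCOC
A11 | alternative 3 | (2R,3S)-3-phenyloxirane-2-carbaldehyde | O=C[C@@H]1O[C@H]1c1ccccc1
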